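**Retrosynthetic overview**

1. Target 18 comes from pentakis(triisopropylsilyl) ether 17 by fluoride cleavage of five Si–O bonds; 17 is cut at C2–C3 (unit 1) and C2''–C3'' (unit 2).
2. Structural feature: in each flavanone unit C2 (C2'') is both benzylic (to ring B at C1', to the pendant ring at C1''') and bound to the ring oxygen O1 (O1''), and it sits next to the C3 (C3'') methylene alpha to the C4 (C4'') ketone. Each pyranone ring is therefore an aryl benzyl ether whose OCH2 C–H bond can take up an acylcarbene placed at C3.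
3. Bis(diazoketone) 16 comes from bis(methyl ketone) 14 by diazo transfer; 14 comes from boronate 7 and iodide 13 by forming the C3'–C8'' biaryl bond.
4. 7 and 13 come from Mitsunobu ethers (O1–CH2, O1''–CH2) of the single free, chelated phenol of each ring A (2, 10). The 8''-aryl regiochemistry is fixed by silylating one OH of 8 and iodinating ortho to the other.
5. Ring order: all benzene rings are bought; the biaryl bond is made first, and both pyranone rings are closed last, together, in one operation.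

Key step: step 12

Remark (axis): the C3'–C8'' axis has three ortho substituents (OMe, O1'', O4') and the target carries no axial descriptor, so it is treated as not configurationally fixed and no axial control is built in.
Remark (catalyst sense): Rh2(PTTL)4, dirhodium tetrakis[N-phthaloyl-tert-leucinate], is used as the enantiomer that gives the 2S sense at both centres; a test on a simple 2-(benzyloxy)aryl diazoketone settles the choice.
Remark (protecting groups): all five phenols are carried as triisopropylsilyl (TIPS) ethers, which should withstand KOAc, K3PO4, LiN(SiMe3)2 and Et3N–H2O and which place no C–H bond within reach of a six-membered insertion.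

**Route**

Step 1
Reactants: 1 2',4',6'-trihydroxyacetophenone
Product: 2 1-[2-hydroxy-4,6-bis(triisopropylsilyloxy)phenyl]ethanone
Conditions: TIPSCl (2.1 equiv), imidazole, DMF, 0 °C to rt (1 dried azeotropically first)
Reagents that add atoms: chlorotriisopropylsilane (TIPSCl), CC(C)[Si](Cl)(C(C)C)C(C)C
Why: Imidazole-mediated phenol silylation should take the para hydroxyl and one ortho hydroxyl and then stop, because the last ortho hydroxyl is held in the hydrogen-bonded chelate with the acetyl carbonyl, as in the usual twofold protection of phloroacetophenone.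

Step 2
Reactants: 3 3-bromo-4-hydroxybenzaldehyde
Product: 4 3-bromo-4-(triisopropylsilyloxy)benzaldehyde
Conditions: TIPSCl (1.1 equiv), imidazole, DMF, rt
Reagents that add atoms: chlorotriisopropylsilane (TIPSCl), CC(C)[Si](Cl)(C(C)C)C(C)C
Why: Standard silyl ether formation on the only hydroxyl, with the aldehyde and the aryl bromide inert.

Step 3
Reactants: 4 3-bromo-4-(triisopropylsilyloxy)benzaldehyde
Product: 5 3-(4,4,5,5-tetramethyl-1,3,2-dioxaborolan-2-yl)-4-(triisopropylsilyloxy)benzaldehyde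
Conditions: B2pin2 (1.2 equiv), Pd(dppf)Cl2 (3 mol %), KOAc (3 equiv), 1,4-dioxane, 85 °C
Reagents that add atoms: bis(pinacolato)diboron, CC1(C)OB(OC1(C)C)B1OC(C)(C)C(C)(C)O1
Why: Miyaura borylation of an aryl bromide with the weak base KOAc tolerates aldehydes and aryl silyl ethers and places boron on the carbon that becomes C3'.

Step 4
Reactants: 5 3-(4,4,5,5-tetramethyl-1,3,2-dioxaborolan-2-yl)-4-(triisopropylsilyloxy)benzaldehyde
Product: 6 [3-(4,4,5,5-tetramethyl-1,3,2-dioxaborolan-2-yl)-4-(triisopropylsilyloxy)phenyl]methanol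
Conditions: NaBH4 (0.5 equiv), THF–MeOH, 0 °C
Reagents that add atoms: none
Why: Borohydride reduction of an aromatic aldehyde is fast at 0 °C and should leave the pinacol boronate and the silyl ether untouched.

Step 5
Reactants: 2 1-[2-hydroxy-4,6-bis(triisopropylsilyloxy)phenyl]ethanone; 6 [3-(4,4,5,5-tetramethyl-1,3,2-dioxaborolan-2-yl)-4-(triisopropylsilyloxy)phenyl]methanol
Product: 7 1-[2-{[3-(4,4,5,5-tetramethyl-1,3,2-dioxaborolan-2-yl)-4-(triisopropylsilyloxy)phenyl]methoxy}-4,6-bis(triisopropylsilyloxy)phenyl]ethanone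
Conditions: PPh3 (1.5 equiv), DIAD (1.5 equiv), THF, 0 °C to rt
Reagents that add atoms: none
Why: Mitsunobu etherification of a primary benzylic alcohol with the acidic, carbonyl-chelated phenol forms the O1–CH2 ether under neutral conditions that spare the silyl ethers and the boronate.

Step 6
Reactants: 8 2',6'-dihydroxy-4'-methoxyacetophenone
Product: 9 1-[2-hydroxy-4-methoxy-6-(triisopropylsilyloxy)phenyl]ethanone
Conditions: TIPSCl (1.05 equiv), imidazole, DMF, 0 °C to rt
Reagents that add atoms: chlorotriisopropylsilane (TIPSCl), CC(C)[Si](Cl)(C(C)C)C(C)C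
Why: The two hydroxyls of 8 are equivalent and after the first silylation the remaining one is locked in the chelate with the carbonyl, so monosilylation should be clean and it marks the oxygen that becomes O5''.

Step 7
Reactants: 9 1-[2-hydroxy-4-methoxy-6-(triisopropylsilyloxy)phenyl]ethanone
Product: 10 1-[2-hydroxy-3-iodo-4-methoxy-6-(triisopropylsilyloxy)phenyl]ethanone
Conditions: NIS (1.05 equiv), MeCN, 0 °C, dark
Reagents that add atoms: N-iodosuccinimide, O=C1CCC(=O)N1I
Why: Electrophilic aromatic iodination should go ortho to the free phenol (C3, between OH and OMe), since the other open position is flanked by the bulky silyl ether, and this places the halogen next to the future O1'' and fixes the 8''-aryl connectivity.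

Step 8
Reactants: 11 4-hydroxybenzyl alcohol
Product: 12 [4-(triisopropylsilyloxy)phenyl]methanol
Conditions: NaH (1.0 equiv), THF, 0 °C, then TIPSCl (1.0 equiv), 0 °C to rt
Reagents that add atoms: chlorotriisopropylsilane (TIPSCl), CC(C)[Si](Cl)(C(C)C)C(C)C
Why: One equivalent of base removes only the phenolic proton, which is far more acidic than the benzylic hydroxyl, so silylation should occur at the phenolic oxygen alone.

Step 9
Reactants: 10 1-[2-hydroxy-3-iodo-4-methoxy-6-(triisopropylsilyloxy)phenyl]ethanone; 12 [4-(triisopropylsilyloxy)phenyl]methanol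
Product: 13 1-[3-iodo-4-methoxy-6-(triisopropylsilyloxy)-2-{[4-(triisopropylsilyloxy)phenyl]methoxy}phenyl]ethanone
Conditions: PPh3 (1.5 equiv), DIAD (1.5 equiv), toluene, 0 °C to rt
Reagents that add atoms: none
Why: Mitsunobu etherification on the only free phenol, made more acidic by the ortho iodine and acetyl groups, installs the O1''–CH2 ether without base.

Step 10
Reactants: 7 1-[2-{[3-(4,4,5,5-tetramethyl-1,3,2-dioxaborolan-2-yl)-4-(triisopropylsilyloxy)phenyl]methoxy}-4,6-bis(triisopropylsilyloxy)phenyl]ethanone; 13 1-[3-iodo-4-methoxy-6-(triisopropylsilyloxy)-2-{[4-(triisopropylsilyloxy)phenyl]methoxy}phenyl]ethanone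
Product: 14 1-[3-{5-[(2-acetyl-3,5-bis(triisopropylsilyloxy)phenoxy)methyl]-2-(triisopropylsilyloxy)phenyl}-4-methoxy-6-(triisopropylsilyloxy)-2-{[4-(triisopropylsilyloxy)phenyl]methoxy}phenyl]ethanone
Conditions: Pd(OAc)2 (5 mol %), SPhos (10 mol %), K3PO4 (3 equiv), toluene–H2O (10:1), 80 °C
Reagents that add atoms: none
Why: Suzuki–Miyaura coupling with a bulky dialkylbiarylphosphine is the established way to tri-ortho-substituted biaryls, the aryl iodide is the only halide present, and TIPS aryl ethers should survive the phosphate base.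

Step 11
Reactants: 14 1-[3-{5-[(2-acetyl-3,5-bis(triisopropylsilyloxy)phenoxy)methyl]-2-(triisopropylsilyloxy)phenyl}-4-methoxy-6-(triisopropylsilyloxy)-2-{[4-(triisopropylsilyloxy)phenyl]methoxy}phenyl]ethanone
Product: 16 bis(diazoketone) (14 with both acetyl groups as diazoacetyl groups ArCOCHN2), via bis(trifluoroacetyl) diketone 15 (not isolated)
Conditions: LiN(SiMe3)2 (2.4 equiv), THF, −78 °C; CF3CO2CH2CF3 (2.8 equiv), −78 °C; dilute HCl work-up; then MsN3 (3 equiv), Et3N (3 equiv), H2O (2 equiv), MeCN, rt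
Reagents that add atoms: 2,2,2-trifluoroethyl trifluoroacetate, O=C(OCC(F)(F)F)C(F)(F)F (its CF3CO group is carried only in 15 and leaves again); methanesulfonyl azide, CS(=O)(=O)N=[N+]=[N-]
Why: This is a detrifluoroacetylative diazo transfer (a Regitz-type deacylative diazo transfer), the standard way from aryl methyl ketones to aryl diazomethyl ketones, in which kinetic enolisation and C-trifluoroacetylation activate each acetyl group, the sulfonyl azide delivers the diazo group and the trifluoroacetyl group leaves on the sulfonamide nitrogen.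

Step 12
Reactants: 16 bis(diazoketone) (14 with both acetyl groups as diazoacetyl groups ArCOCHN2)
Product: 17 (2S)-7-methoxy-8-{5-[(2S)-4-oxo-5,7-bis(triisopropylsilyloxy)chroman-2-yl]-2-(triisopropylsilyloxy)phenyl}-5-(triisopropylsilyloxy)-2-[4-(triisopropylsilyloxy)phenyl]chroman-4-one
Conditions: Rh2(PTTL)4 (3 mol %, enantiomer that gives 2S,2''S), PhCF3, 4 Å MS, 0 °C to rt, 16 added slowly by syringe pump
Reagents that add atoms: none
Why: Each diazoketone loses N2 at the divalent rhodium catalyst and the electrophilic acylcarbene at C3 (C3'') inserts, in a concerted, asynchronous, hydride-transfer-like transition state, into one C–H bond of the neighbouring ArO–CH2–Ar group, the two ends reacting independently. The closest known reaction type is the chiral dirhodium carboxylate catalysed intramolecular C–H insertion of 2-alkoxyaryl diazoketones to chroman-4-ones. Each pyranone ring closes by 1,6-insertion through a six-membered transition state (C3, C4, C4a, C8a, O1, C2), forming C2–C3 and C2''–C3''; the otherwise preferred five-membered mode does not exist because the fifth atom is the ether oxygen. C2 and C2'' are set by the catalyst alone, whose pocket of four N-phthaloyl-tert-leucinate ligands selects one enantiotopic hydrogen of each CH2 group, and because the centres are remote and set independently, wrong insertions should end up mostly in the (2S,2''R) and (2R,2''S) diastereomers, to be removed by chromatography. The step needs insertion to outrun attack of the carbene on O1 or O1'' (five-membered oxonium ylide, then 1,2-benzyl shift to a 2-benzylbenzofuran-3-one) and on O5 or O5''; it is helped by the double activation of the C–H bonds (alpha-oxygen and para-silyloxyaryl), by ether lone pairs that are delocalised into an acylated ring and, at O1'', screened by the C8'' aryl group, by silyl ethers that are too hindered to form ylides and have no C–H bond within reach of a six-membered transition state, and by a carboxylate-bridged rhodium catalyst in a non-coordinating solvent with slow addition.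

Step 13
Reactants: 17 (2S)-7-methoxy-8-{5-[(2S)-4-oxo-5,7-bis(triisopropylsilyloxy)chroman-2-yl]-2-(triisopropylsilyloxy)phenyl}-5-(triisopropylsilyloxy)-2-[4-(triisopropylsilyloxy)phenyl]chroman-4-one
Product: 18 (2S)-8-{5-[(2S)-5,7-dihydroxy-4-oxochroman-2-yl]-2-hydroxyphenyl}-5-hydroxy-2-(4-hydroxyphenyl)-7-methoxychroman-4-one (CNP0237714.1)
Conditions: HF·pyridine (excess), pyridine, THF, 0 °C to rt
Reagents that add atoms: none
Why: Fluoride cleaves the five aryl Si–O bonds, and the buffered, non-basic medium avoids the base-induced ring opening to chalcones (retro-oxa-Michael) that would scramble C2 and C2''.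

**Compound list**

1 | 2',4',6'-trihydroxyacetophenone | CC(=O)c1c(O)cc(O)cc1O | starting material
2 | 1-[2-hydroxy-4,6-bis(triisopropylsilyloxy)phenyl]ethanone | CC(=O)c1c(O)cc(O[Si](C(C)C)(C(C)C)C(C)C)cc1O[Si](C(C)C)(C(C)C)C(C)C | intermediate
3 | 3-bromo-4-hydroxybenzaldehyde | O=Cc1ccc(O)c(Br)c1 | starting material
4 | 3-bromo-4-(triisopropylsilyloxy)benzaldehyde | O=Cc1ccc(O[Si](C(C)C)(C(C)C)C(C)C)c(Br)c1 | intermediate
5 | 3-(4,4,5,5-tetramethyl-1,3,2-dioxaborolan-2-yl)-4-(triisopropylsilyloxy)benzaldehyde | O=Cc1ccc(O[Si](C(C)C)(C(C)C)C(C)C)c(B2OC(C)(C)C(C)(C)O2)c1 | intermediate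
6 | [3-(4,4,5,5-tetramethyl-1,3,2-dioxaborolan-2-yl)-4-(triisopropylsilyloxy)phenyl]methanol | OCc1ccc(O[Si](C(C)C)(C(C)C)C(C)C)c(B2OC(C)(C)C(C)(C)O2)c1 | intermediate
7 | 1-[2-{[3-(4,4,5,5-tetramethyl-1,3,2-dioxaborolan-2-yl)-4-(triisopropylsilyloxy)phenyl]methoxy}-4,6-bis(triisopropylsilyloxy)phenyl]ethanone | CC(=O)c1c(OCc2ccc(O[Si](C(C)C)(C(C)C)C(C)C)c(B3OC(C)(C)C(C)(C)O3)c2)cc(O[Si](C(C)C)(C(C)C)C(C)C)cc1O[Si](C(C)C)(C(C)C)C(C)C | intermediate
8 | 2',6'-dihydroxy-4'-methoxyacetophenone | COc1cc(O)c(C(C)=O)c(O)c1 | starting material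
9 | 1-[2-hydroxy-4-methoxy-6-(triisopropylsilyloxy)phenyl]ethanone | COc1cc(O)c(C(C)=O)c(O[Si](C(C)C)(C(C)C)C(C)C)c1 | intermediate
10 | 1-[2-hydroxy-3-iodo-4-methoxy-6-(triisopropylsilyloxy)phenyl]ethanone | COc1cc(O[Si](C(C)C)(C(C)C)C(C)C)c(C(C)=O)c(O)c1I | intermediate
11 | 4-hydroxybenzyl alcohol | OCc1ccc(O)cc1 | starting material
12 | [4-(triisopropylsilyloxy)phenyl]methanol | OCc1ccc(O[Si](C(C)C)(C(C)C)C(C)C)cc1 | intermediate
13 | 1-[3-iodo-4-methoxy-6-(triisopropylsilyloxy)-2-{[4-(triisopropylsilyloxy)phenyl]methoxy}phenyl]ethanone | COc1cc(O[Si](C(C)C)(C(C)C)C(C)C)c(C(C)=O)c(OCc2ccc(O[Si](C(C)C)(C(C)C)C(C)C)cc2)c1I | intermediate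
14 | 1-[3-{5-[(2-acetyl-3,5-bis(triisopropylsilyloxy)phenoxy)methyl]-2-(triisopropylsilyloxy)phenyl}-4-methoxy-6-(triisopropylsilyloxy)-2-{[4-(triisopropylsilyloxy)phenyl]methoxy}phenyl]ethanone | COc1cc(O[Si](C(C)C)(C(C)C)C(C)C)c(C(C)=O)c(OCc2ccc(O[Si](C(C)C)(C(C)C)C(C)C)cc2)c1-c1cc(COc2cc(O[Si](C(C)C)(C(C)C)C(C)C)cc(O[Si](C(C)C)(C(C)C)C(C)C)c2C(C)=O)ccc1O[Si](C(C)C)(C(C)C)C(C)C | intermediate
15 | bis(trifluoroacetyl) diketone: 14 with each acetyl group as a 4,4,4-trifluoro-3-oxobutanoyl group (ArCOCH2COCF3) | COc1cc(O[Si](C(C)C)(C(C)C)C(C)C)c(C(=O)CC(=O)C(F)(F)F)c(OCc2ccc(O[Si](C(C)C)(C(C)C)C(C)C)cc2)c1-c1cc(COc2cc(O[Si](C(C)C)(C(C)C)C(C)C)cc(O[Si](C(C)C)(C(C)C)C(C)C)c2C(=O)CC(=O)C(F)(F)F)ccc1O[Si](C(C)C)(C(C)C)C(C)C | intermediate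
16 | bis(diazoketone): 14 with each acetyl group as a diazoacetyl group (ArCOCHN2) | COc1cc(O[Si](C(C)C)(C(C)C)C(C)C)c(C(=O)C=[N+]=[N-])c(OCc2ccc(O[Si](C(C)C)(C(C)C)C(C)C)cc2)c1-c1cc(COc2cc(O[Si](C(C)C)(C(C)C)C(C)C)cc(O[Si](C(C)C)(C(C)C)C(C)C)c2C(=O)C=[N+]=[N-])ccc1O[Si](C(C)C)(C(C)C)C(C)C | intermediate
17 | (2S)-7-methoxy-8-{5-[(2S)-4-oxo-5,7-bis(triisopropylsilyloxy)chroman-2-yl]-2-(triisopropylsilyloxy)phenyl}-5-(triisopropylsilyloxy)-2-[4-(triisopropylsilyloxy)phenyl]chroman-4-one | COc1cc(O[Si](C(C)C)(C(C)C)C(C)C)c2c(c1-c1cc([C@@H]3CC(=O)c4c(O[Si](C(C)C)(C(C)C)C(C)C)cc(O[Si](C(C)C)(C(C)C)C(C)C)cc4O3)ccc1O[Si](C(C)C)(C(C)C)C(C)C)O[C@H](c1ccc(O[Si](C(C)C)(C(C)C)C(C)C)cc1)CC2=O | intermediate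
18 | (2S)-8-{5-[(2S)-5,7-dihydroxy-4-oxochroman-2-yl]-2-hydroxyphenyl}-5-hydroxy-2-(4-hydroxyphenyl)-7-methoxychroman-4-one (CNP0237714.1) | COc1cc(O)c2c(c1-c1cc([C@@H]3CC(=O)c4c(O)cc(O)cc4O3)ccc1O)O[C@H](c1ccc(O)cc1)CC2=O | target

**Step count and risks**

Total step count: 13. Longest linear sequence: 8 steps (from 3: steps 2, 3, 4, 5, 10, 11, 12, 13).

Steps most likely to fail:

Step 12. The carbene may be diverted to the ether oxygen (oxonium ylide formation followed by 1,2-benzyl shift), or the enantiotopic hydrogens may be told apart poorly, so that stereoisomer mixtures form. Fallback: the two pyranone rings are made instead by rhodium-catalysed asymmetric 1,4-addition of arylboronic acids to chromones (Hayashi–Miyaura type), known chemistry for flavanones. It sets out from 10 and 2 and comes back at 17.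
- Unit 2: phenol 10 is condensed with DMF dimethyl acetal to enaminone F1 and closed with HCl in CH2Cl2 to 8-iodochromone F2. 1,4-Addition of purchased [4-(triisopropylsilyloxy)phenyl]boronic acid to F2 ([RhCl(C2H4)2]2, an electron-poor bisphosphine of the MeO-BIPHEP type in the antipode that gives 2S, aqueous toluene) should give (2S)-8-iodoflavanone F3, the aryl iodide being inert to monovalent rhodium.
- Unit 1 chromone: in the same way 2 gives enaminone F4 and 5,7-bis(silyloxy)chromone F5.
- Ring B donor: purchased 2-bromo-4-iodophenol is silylated (TIPSCl, imidazole) to aryl silyl ether F6, and iodine–magnesium exchange (iPrMgCl·LiCl, −40 °C) followed by B(OMe)3 and mild acid gives boronic acid F7.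
- Union: asymmetric 1,4-addition of F7 to F5 gives (2S)-3'-bromoflavanone F8. Miyaura borylation (Pd(dppf)Cl2, B2pin2, KOAc) gives boronate F9. Suzuki–Miyaura coupling of F9 with F3 under weakly basic conditions (Pd(OAc)2, SPhos, KF, THF–H2O, 50 °C) forms the C3'–C8'' bond and gives 17.

Step 11. Oxygen-to-oxygen silyl migration within the doubly ortho-substituted lithium enolates, or loss of the acyl-activated silyl ethers in the amine–water medium, may erode the twofold transfer. Fallback: enolate chemistry is avoided. It sets out from 14 and comes back at 16. Ketone 14 is heated with tert-butoxybis(dimethylamino)methane in toluene to bis(enaminone) F10, which is treated with MsN3 in MeCN at rt. The azide adds across each enamine C=C bond and the triazoline fragments to the diazoketone and an N-sulfonylformamidine (diazo transfer to enaminones, known).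

Step 10. The fully loaded boronate 7 may transmetalate slowly and protodeboronate, or the acyl-activated silyl ethers of its ring A may be lost to the base. Fallback: the biaryl bond is made before the second ether. It sets out from 5 and 13 and comes back at 14. The two are coupled under the same catalyst to keto-aldehyde F11 (a smaller, electron-poorer boronate, with only three silyl ethers exposed). NaBH4 at −20 °C reduces the aldehyde, in the presence of the hindered, electron-rich aryl ketone, to benzylic alcohol F12, and Mitsunobu reaction of F12 with 2 (PPh3, DIAD) gives 14.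

**Further compounds**

F1 | step 12 | (E)-3-(dimethylamino)-1-[2-hydroxy-3-iodo-4-methoxy-6-(triisopropylsilyloxy)phenyl]prop-2-en-1-one | COc1cc(O[Si](C(C)C)(C(C)C)C(C)C)c(C(=O)/C=C/N(C)C)c(O)c1I
F2 | step 12 | 8-iodo-7-methoxy-5-(triisopropylsilyloxy)-4H-chromen-4-one | COc1cc(O[Si](C(C)C)(C(C)C)C(C)C)c2c(c1I)OC=CC2=O
F3 | step 12 | (2S)-8-iodo-7-methoxy-5-(triisopropylsilyloxy)-2-[4-(triisopropylsilyloxy)phenyl]chroman-4-one | COc1cc(O[Si](C(C)C)(C(C)C)C(C)C)c2c(c1I)O[C@H](c1ccc(O[Si](C(C)C)(C(C)C)C(C)C)cc1)CC2=O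
F4 | step 12 | (E)-3-(dimethylamino)-1-[2-hydroxy-4,6-bis(triisopropylsilyloxy)phenyl]prop-2-en-1-one | CN(C)/C=C/C(=O)c1c(O)cc(O[Si](C(C)C)(C(C)C)C(C)C)cc1O[Si](C(C)C)(C(C)C)C(C)C
F5 | step 12 | 5,7-bis(triisopropylsilyloxy)-4H-chromen-4-one | O=C1C=COc2cc(O[Si](C(C)C)(C(C)C)C(C)C)cc(O[Si](C(C)C)(C(C)C)C(C)C)c12
F6 | step 12 | (2-bromo-4-iodophenoxy)triisopropylsilane | Brc1cc(I)ccc1O[Si](C(C)C)(C(C)C)C(C)C
F7 | step 12 | [3-bromo-4-(triisopropylsilyloxy)phenyl]boronic acid | OB(O)c1ccc(O[Si](C(C)C)(C(C)C)C(C)C)c(Br)c1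
F8 | step 12 | (2S)-2-[3-bromo-4-(triisopropylsilyloxy)phenyl]-5,7-bis(triisopropylsilyloxy)chroman-4-one | Brc1cc([C@@H]2CC(=O)c3c(O[Si](C(C)C)(C(C)C)C(C)C)cc(O[Si](C(C)C)(C(C)C)C(C)C)cc3O2)ccc1O[Si](C(C)C)(C(C)C)C(C)C
F9 | step 12 | (2S)-2-[3-(4,4,5,5-tetramethyl-1,3,2-dioxaborolan-2-yl)-4-(triisopropylsilyloxy)phenyl]-5,7-bis(triisopropylsilyloxy)chroman-4-one | CC1(C)OB(OC1(C)C)c1cc([C@@H]2CC(=O)c3c(O[Si](C(C)C)(C(C)C)C(C)C)cc(O[Si](C(C)C)(C(C)C)C(C)C)cc3O2)ccc1O[Si](C(C)C)(C(C)C)C(C)C
F10 | step 11 | bis(enaminone): 14 with each acetyl group as an (E)-3-(dimethylamino)prop-2-enoyl group | COc1cc(O[Si](C(C)C)(C(C)C)C(C)C)c(C(=O)/C=C/N(C)C)c(OCc2ccc(O[Si](C(C)C)(C(C)C)C(C)C)cc2)c1-c1cc(COc2cc(O[Si](C(C)C)(C(C)C)C(C)C)cc(O[Si](C(C)C)(C(C)C)C(C)C)c2C(=O)/C=C/N(C)C)ccc1O[Si](C(C)C)(C(C)C)C(C)C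
F11 | step 10 | 3-[3-acetyl-6-methoxy-4-(triisopropylsilyloxy)-2-{[4-(triisopropylsilyloxy)phenyl]methoxy}phenyl]-4-(triisopropylsilyloxy)benzaldehyde | COc1cc(O[Si](C(C)C)(C(C)C)C(C)C)c(C(C)=O)c(OCc2ccc(O[Si](C(C)C)(C(C)C)C(C)C)cc2)c1-c1cc(C=O)ccc1O[Si](C(C)C)(C(C)C)C(C)C
F12 | step 10 | 1-[3-[5-(hydroxymethyl)-2-(triisopropylsilyloxy)phenyl]-4-methoxy-6-(triisopropylsilyloxy)-2-{[4-(triisopropylsilyloxy)phenyl]methoxy}phenyl]ethanone | COc1cc(O[Si](C(C)C)(C(C)C)C(C)C)c(C(C)=O)c(OCc2ccc(O[Si](C(C)C)(C(C)C)C(C)C)cc2)c1-c1cc(CO)ccc1O[Si](C(C)C)(C(C)C)C(C)C
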